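**Retrosynthetic overview**
1. Target ⇐ removal of four MOM ethers from the (2S)-tetra-MOM flavanone ⇐ kinetic resolution of the racemic flavanone by asymmetric transfer hydrogenation.
2. Ring C ⇐ O1–C2 disconnection: intramolecular oxa-Michael closure of a 2'-hydroxychalcone.
3. Key C–C disconnection (C2–C3 of the flavanone): intermolecular Claisen–Schmidt aldol condensation of a ring A methyl ketone with a ring B aldehyde.
4. Ring A ketone ⇐ phloracetophenone (bis-O-allylation, double Claisen, bis-MOM, cross-metathesis with 2-methyl-2-butene). Ring B aldehyde ⇐ resorcinol (MOM, then two directed ortho-lithiations: prenyl bromide, then DMF).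
5. Ring order: aromatic rings A and B are bought in. Ring C is the only ring built, and it is built last.

Assumption: the stereocentre in the SMILES reads as (2S), and ≥98 % ee after a catalytic kinetic resolution counts as the single enantiomer (prenyl = 3-methylbut-2-en-1-yl, MOM = CH2OCH3).

**Route**

Step 1
Reactants: 1 resorcinol
Product: 2 1,3-bis(methoxymethoxy)benzene
Conditions: MOMCl (2.5 equiv), i-Pr2NEt (3 equiv), CH2Cl2, 0 °C → rt
Reagents that add atoms: chloromethyl methyl ether (MOMCl), COCCl
Why: O-alkylation of both phenols (MOM acetal protection) gives base-stable ethers that also act as strong directing groups for the lithiations that follow.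

Step 2
Reactants: 2 1,3-bis(methoxymethoxy)benzene
Product: 4 1,3-bis(methoxymethoxy)-2-prenylbenzene, via aryllithium 3 (not isolated)
Conditions: n-BuLi (1.1 equiv), THF, 0 °C → rt, 1.5 h; prenyl bromide (1.2 equiv), −78 °C → rt
Reagents that add atoms: prenyl bromide, CC(C)=CCBr
Why: Directed ortho-metalation occurs only at C2, which is flanked by both OMOM groups, and SN2 alkylation of the aryllithium by the primary allylic bromide gives the linear prenyl group.

Step 3
Reactants: 4 1,3-bis(methoxymethoxy)-2-prenylbenzene
Product: 7 2,4-bis(methoxymethoxy)-3-prenylbenzaldehyde, via C4-aryllithium 5 (not isolated), via lithium hemiaminal alkoxide 6 (not isolated)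
Conditions: n-BuLi (1.2 equiv), TMEDA (1.2 equiv), THF, −20 → 0 °C, 1.5 h; DMF (3 equiv), −78 °C → rt; H2O quench
Reagents that add atoms: N,N-dimethylformamide (DMF), CN(C)C=O
Why: A second directed ortho-metalation takes the only remaining kind of position next to an OMOM group, and Bouveault-type formylation with DMF releases the aldehyde when the tetrahedral adduct collapses on aqueous quench.

Step 4
Reactants: 8 2,4,6-trihydroxyacetophenone
Product: 9 1-[2,4-bis(allyloxy)-6-hydroxyphenyl]ethan-1-one
Conditions: allyl bromide (2.1 equiv), K2CO3 (2.2 equiv), acetone, reflux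
Reagents that add atoms: allyl bromide, C=CCBr
Why: In this Williamson ether synthesis two phenols are alkylated while the third is held back by its hydrogen bond to the acetyl carbonyl.

Step 5
Reactants: 9 1-[2,4-bis(allyloxy)-6-hydroxyphenyl]ethan-1-one
Product: 11 1-(3,5-diallyl-2,4,6-trihydroxyphenyl)ethan-1-one, via mono-rearranged allylphenol 10 (not isolated)
Conditions: PhNEt2, 200 °C, argon, sealed tube, 6 h
Reagents that add atoms: none
Why: Two aromatic Claisen [3,3]-sigmatropic rearrangements (ortho, or para by Claisen–Cope if C3 fills first), each followed by tautomerisation, can end only on the two free ring carbons C3 and C5, so every pathway converges on 11.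

Step 6
Reactants: 11 1-(3,5-diallyl-2,4,6-trihydroxyphenyl)ethan-1-one
Product: 12 1-[3,5-diallyl-2-hydroxy-4,6-bis(methoxymethoxy)phenyl]ethan-1-one
Conditions: MOMCl (2.3 equiv), i-Pr2NEt (3 equiv), CH2Cl2, 0 °C → rt
Reagents that add atoms: chloromethyl methyl ether (MOMCl), COCCl
Why: In this selective MOM protection the two ortho-hydroxyls of symmetric 11 are equivalent, and once the 4-OH and one of them are capped the last one is deactivated by chelation to the ketone, which keeps the nucleophile needed for ring C.

Step 7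
Reactants: 12 1-[3,5-diallyl-2-hydroxy-4,6-bis(methoxymethoxy)phenyl]ethan-1-one
Product: 13 1-[2-hydroxy-4,6-bis(methoxymethoxy)-3,5-diprenylphenyl]ethan-1-one
Conditions: second-generation Grubbs catalyst (H2IMes)(PCy3)Cl2Ru=CHPh (5 mol %), 2-methyl-2-butene/CH2Cl2 (1:1), 40 °C, sealed tube
Reagents that add atoms: 2-methyl-2-butene, CC=C(C)C
Why: Olefin cross-metathesis of both terminal allyl groups with excess 2-methyl-2-butene is driven by loss of a volatile alkene and turns each allyl into a prenyl group without regiochemical ambiguity, and the trisubstituted product alkenes no longer react with the catalyst.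

Step 8
Reactants: 13 1-[2-hydroxy-4,6-bis(methoxymethoxy)-3,5-diprenylphenyl]ethan-1-one; 7 2,4-bis(methoxymethoxy)-3-prenylbenzaldehyde
Product: 15 (E)-3-[2,4-bis(methoxymethoxy)-3-prenylphenyl]-1-[2-hydroxy-4,6-bis(methoxymethoxy)-3,5-diprenylphenyl]prop-2-en-1-one, via racemic aldol adduct 14 (not isolated)
Conditions: KOH (50 % aq, 20 equiv), EtOH, argon, rt, 48 h (7: 1.2 equiv)
Reagents that add atoms: none
Why: In this Claisen–Schmidt crossed aldol condensation only 13 can enolise and only 7 is an aldehyde, so the enolate adds intermolecularly to 7 to form the future C2–C3 bond, and E1cB dehydration of 14 gives the conjugated E-enone.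

Step 9
Reactants: 15 the (E)-chalcone
Product: 16 racemic 5,7-bis(methoxymethoxy)-2-[2,4-bis(methoxymethoxy)-3-prenylphenyl]-6,8-diprenylchroman-4-one
Conditions: NaOAc (10 equiv), EtOH, reflux, 36 h (recovered 15 resubmitted)
Reagents that add atoms: none
Why: Base-catalysed 6-endo-trig intramolecular oxa-Michael addition of the 2'-phenoxide closes ring C, the equilibrium favours the flavanone because the 2',6'-disubstituted chalcone is twisted out of conjugation, and C2 is formed racemic at this stage.

Step 10
Reactants: 16 the racemic tetra-MOM flavanone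
Product: 17 (2S)-5,7-bis(methoxymethoxy)-2-[2,4-bis(methoxymethoxy)-3-prenylphenyl]-6,8-diprenylchroman-4-one
Conditions: Cp*RhCl[(R,R)-TsDPEN] (1 mol %), HCO2H/Et3N (5:2), EtOAc, rt to 40 °C, stopped at ca. 55 % conversion (chiral HPLC control), chromatography
Reagents that add atoms: none
Why: In this Noyori–Ikariya asymmetric transfer hydrogenation run as a kinetic resolution, the (R,R)-catalyst delivers hydride to the carbonyl face that gives a (4R)-carbinol, which is fast only for the (2R)-ketone because it leads to the favoured 2,4-cis flavan-4-ol, so the ketone left untouched is (2S)-17 in high ee while prenyl alkenes and MOM ethers are inert.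

Step 11
Reactants: 17 the (2S)-tetra-MOM flavanone
Product: 18 (2S)-5,7-dihydroxy-2-[2,4-dihydroxy-3-prenylphenyl]-6,8-diprenylchroman-4-one (target)
Conditions: HCl (1.25 M in MeOH, diluted to ca. 0.3 M), MeOH, 0 °C → rt, stopped at full conversion; pH 6 phosphate buffer work-up
Reagents that add atoms: none
Why: Acid-catalysed transacetalisation of the four MOM acetals to methanol frees the phenols in acid too dilute and cold to protonate the prenyl alkenes, and the (2S) centre is kept because ring opening by retro-oxa-Michael reaction is negligible without base.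

**Compound list**
1 | resorcinol | Oc1cccc(O)c1 | starting material
2 | 1,3-bis(methoxymethoxy)benzene | COCOc1cccc(OCOC)c1 | intermediate
3 | [2,6-bis(methoxymethoxy)phenyl]lithium | [Li]c1c(OCOC)cccc1OCOC | intermediate (not isolated)
4 | 1,3-bis(methoxymethoxy)-2-(3-methylbut-2-en-1-yl)benzene | COCOc1cccc(OCOC)c1CC=C(C)C | intermediate
5 | [2,4-bis(methoxymethoxy)-3-(3-methylbut-2-en-1-yl)phenyl]lithium | [Li]c1ccc(OCOC)c(CC=C(C)C)c1OCOC | intermediate (not isolated)
6 | lithium [2,4-bis(methoxymethoxy)-3-(3-methylbut-2-en-1-yl)phenyl](dimethylamino)methanolate, racemic | [Li]OC(N(C)C)c1ccc(OCOC)c(CC=C(C)C)c1OCOC | intermediate (not isolated)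
7 | 2,4-bis(methoxymethoxy)-3-(3-methylbut-2-en-1-yl)benzaldehyde | O=Cc1ccc(OCOC)c(CC=C(C)C)c1OCOC | intermediate
8 | 2,4,6-trihydroxyacetophenone (phloracetophenone) | CC(=O)c1c(O)cc(O)cc1O | starting material
9 | 1-[2,4-bis(allyloxy)-6-hydroxyphenyl]ethan-1-one | CC(=O)c1c(O)cc(OCC=C)cc1OCC=C | intermediate
10 | 1-[3-allyl-4-(allyloxy)-2,6-dihydroxyphenyl]ethan-1-one | CC(=O)c1c(O)cc(OCC=C)c(CC=C)c1O | intermediate (not isolated)
11 | 1-(3,5-diallyl-2,4,6-trihydroxyphenyl)ethan-1-one | CC(=O)c1c(O)c(CC=C)c(O)c(CC=C)c1O | intermediate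
12 | 1-[3,5-diallyl-2-hydroxy-4,6-bis(methoxymethoxy)phenyl]ethan-1-one | CC(=O)c1c(O)c(CC=C)c(OCOC)c(CC=C)c1OCOC | intermediate
13 | 1-[2-hydroxy-4,6-bis(methoxymethoxy)-3,5-bis(3-methylbut-2-en-1-yl)phenyl]ethan-1-one | CC(=O)c1c(O)c(CC=C(C)C)c(OCOC)c(CC=C(C)C)c1OCOC | intermediate
14 | racemic 3-hydroxy-3-[2,4-bis(methoxymethoxy)-3-prenylphenyl]-1-[2-hydroxy-4,6-bis(methoxymethoxy)-3,5-diprenylphenyl]propan-1-one | CC(C)=CCc1c(OCOC)ccc(C(O)CC(=O)c2c(O)c(CC=C(C)C)c(OCOC)c(CC=C(C)C)c2OCOC)c1OCOC | intermediate (not isolated)
15 | (E)-3-[2,4-bis(methoxymethoxy)-3-prenylphenyl]-1-[2-hydroxy-4,6-bis(methoxymethoxy)-3,5-diprenylphenyl]prop-2-en-1-one | CC(C)=CCc1c(OCOC)ccc(/C=C/C(=O)c2c(O)c(CC=C(C)C)c(OCOC)c(CC=C(C)C)c2OCOC)c1OCOC | intermediate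
16 | racemic 5,7-bis(methoxymethoxy)-2-[2,4-bis(methoxymethoxy)-3-prenylphenyl]-6,8-diprenylchroman-4-one | CC(C)=CCc1c(OCOC)ccc(C2CC(=O)c3c(OCOC)c(CC=C(C)C)c(OCOC)c(CC=C(C)C)c3O2)c1OCOC | intermediate
17 | (2S)-5,7-bis(methoxymethoxy)-2-[2,4-bis(methoxymethoxy)-3-prenylphenyl]-6,8-diprenylchroman-4-one | CC(C)=CCc1c(OCOC)ccc([C@@H]2CC(=O)c3c(OCOC)c(CC=C(C)C)c(OCOC)c(CC=C(C)C)c3O2)c1OCOC | intermediate
18 | (2S)-5,7-dihydroxy-2-[2,4-dihydroxy-3-prenylphenyl]-6,8-diprenylchroman-4-one | CC(C)=CCc1c(O)ccc([C@@H]2CC(=O)c3c(O)c(CC=C(C)C)c(O)c(CC=C(C)C)c3O2)c1O | target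

**Totals**
Total step count: 11.
Longest linear sequence: 8 steps (steps 4–11, from 8). The ring B branch (steps 1–3) joins at step 8.

**Three steps most likely to fail**

Step 10 (kinetic resolution). The C4 carbonyl is electron-rich and is crowded by the 5-OMOM group and the 6-prenyl group behind it. Hydride transfer may therefore be slow, or the selectivity factor too low, and the yield cannot exceed 50 %. The fallback sets out from 16 and comes back at 17. It replaces the reaction by a physical separation: preparative HPLC or SFC of 16 on an amylose tris(3,5-dimethylphenylcarbamate) chiral stationary phase. Compound 17 is recognised by circular dichroism, since a (2S)-flavanone shows a positive band near 330 nm and a negative band near 290 nm. The unwanted (2R)-tetra-MOM flavanone F1 is refluxed with NaOAc in EtOH, which re-equilibrates it through chalcone 15 to racemic 16 for re-injection.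

Step 11 (global MOM removal). Every prenyl group sits next to at least one phenol that is being freed. Too much acid closes 2,2-dimethylchromans, and a basic work-up opens ring C and erodes the ee. The fallback sets out from 17 and comes back at 18. It exchanges the acetals for silicon without any Brønsted acid. TESOTf with 2,2'-bipyridyl in CH2Cl2 at 0 °C converts aryl MOM ethers directly into aryl silyl ethers, giving the (2S)-tetrakis(triethylsilyl) ether F2. This is then desilylated with Et3N·3HF in THF at 0 °C to give 18.

Step 5 (double Claisen). At 200 °C the polyphenolic products can cyclise to dihydrobenzofurans, lose the acetyl group or darken by oxidation, so the yield may be poor. The fallback sets out from 8 and comes back at 13, bypassing 9–12. Phloracetophenone is C-prenylated directly as its phenoxide with prenyl bromide (2.1 equiv) and KOH (aq) at 0 °C → rt. This gives 2,4,6-trihydroxy-3,5-diprenylacetophenone F3 in moderate yield, which is separated by chromatography from the mono-, geminal di- and triprenylated by-products. Selective bis-protection with MOMCl and i-Pr2NEt in CH2Cl2, as in step 6, then gives 13.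

**Further compounds**
F1 | step 10 | (2R)-5,7-bis(methoxymethoxy)-2-[2,4-bis(methoxymethoxy)-3-prenylphenyl]-6,8-diprenylchroman-4-one | CC(C)=CCc1c(OCOC)ccc([C@H]2CC(=O)c3c(OCOC)c(CC=C(C)C)c(OCOC)c(CC=C(C)C)c3O2)c1OCOC
F2 | step 11 | (2S)-5,7-bis(triethylsilyloxy)-2-[2,4-bis(triethylsilyloxy)-3-prenylphenyl]-6,8-diprenylchroman-4-one | CC(C)=CCc1c(O[Si](CC)(CC)CC)ccc([C@@H]2CC(=O)c3c(O[Si](CC)(CC)CC)c(CC=C(C)C)c(O[Si](CC)(CC)CC)c(CC=C(C)C)c3O2)c1O[Si](CC)(CC)CC
F3 | step 5 | 1-[2,4,6-trihydroxy-3,5-bis(3-methylbut-2-en-1-yl)phenyl]ethan-1-one | CC(=O)c1c(O)c(CC=C(C)C)c(O)c(CC=C(C)C)c1O
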